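## Retrosynthetic overview

- Schizotenuin A is released at the end from its nona-O-allyl derivative (seven aryl allyl ethers, two allyl esters) by one deallylation with zerovalent palladium.
- The cinnamate C=C comes from a Knoevenagel–Doebner condensation of a benzofuran-5-carbaldehyde with the malonic half ester of allyl-protected (R)-danshensu; the C3 ester comes from acylating the same protected danshensu alcohol with the benzofuran-3-carbonyl chloride.
- The benzofuran C2–C3 bond is made by a crossed Claisen condensation between a ring A arylacetate enolate and 3,4-bis(allyloxy)benzoyl chloride; acid then removes the MOM groups and closes the furan ring by cyclodehydration (the only ring formed in the route).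
- The ring A arylacetate comes from 5-bromovanillin (demethylation, MOM protection, acetal, coupling with a zinc ester enolate); the aroyl chloride comes from ethyl 3,4-dihydroxybenzoate.
- Both (R) stereocentres come from methyl (R)-glycidate, opened at C3 by an aryl Grignard reagent under copper catalysis.

Assumption: 5-bromovanillin, ethyl 3,4-dihydroxybenzoate, 4-bromocatechol and methyl (R)-glycidate are bought; small reagents that deliver only a protecting group or a short carbon unit are named with SMILES in the steps and are not numbered.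

## Route

Step 1
Reactants: 1 5-bromovanillin (3-bromo-4-hydroxy-5-methoxybenzaldehyde)
Product: 2 3-bromo-4,5-dihydroxybenzaldehyde
Conditions: AlCl3 (1.1 equiv), pyridine (4.4 equiv), CH2Cl2, reflux, 24 h; then 2 M HCl
Reagents that add atoms: none
Why: Lewis acid-assisted aryl methyl ether cleavage, in which the aluminium chelate of the o-hydroxyanisole is demethylated by pyridine (SN2 at methyl) while aldehyde and bromide stay untouched.

Step 2
Reactants: 2 3-bromo-4,5-dihydroxybenzaldehyde
Product: 3 3-bromo-4,5-bis(methoxymethoxy)benzaldehyde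
Conditions: MOMCl (3 equiv), iPr2NEt (4 equiv), CH2Cl2, 0 °C to rt
Reagents that add atoms: chloromethyl methyl ether, COCCl
Why: Williamson-type O-alkylation of both phenols gives base-stable MOM ethers that acid can remove together later.

Step 3
Reactants: 3 3-bromo-4,5-bis(methoxymethoxy)benzaldehyde
Product: 4 1-bromo-5-(dimethoxymethyl)-2,3-bis(methoxymethoxy)benzene
Conditions: HC(OMe)3 (3 equiv), MeOH, PPTS (5 mol%), rt; Et3N quench
Reagents that add atoms: trimethyl orthoformate, COC(OC)OC; methanol, CO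
Why: Mild acid-catalysed acetalisation driven by the orthoformate masks the aldehyde against the zinc and lithium enolates of steps 4 and 8 without cleaving the MOM ethers.

Step 4
Reactants: 4 1-bromo-5-(dimethoxymethyl)-2,3-bis(methoxymethoxy)benzene
Product: 5 ethyl 2-[5-(dimethoxymethyl)-2,3-bis(methoxymethoxy)phenyl]acetate
Conditions: BrCH2CO2Et (1.6 equiv), Zn dust (2 equiv), TMSCl (cat.), THF, 40 °C, giving BrZnCH2CO2Et; then 4, Pd2(dba)3 (2 mol%), XPhos (8 mol%), THF, 60 °C
Reagents that add atoms: ethyl bromoacetate, CCOC(=O)CBr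
Why: Negishi cross-coupling of a Reformatsky reagent (palladium-catalysed α-arylation of a zinc ester enolate) runs under neutral conditions that acetal and MOM groups tolerate.

Step 5
Reactants: 6 ethyl 3,4-dihydroxybenzoate
Product: 7 ethyl 3,4-bis(allyloxy)benzoate
Conditions: allyl bromide (2.5 equiv), K2CO3 (3 equiv), DMF, 60 °C
Reagents that add atoms: allyl bromide, C=CCBr
Why: Williamson ether synthesis installs the allyl groups that stay on this catechol until the last step.

Step 6
Reactants: 7 ethyl 3,4-bis(allyloxy)benzoate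
Product: 8 3,4-bis(allyloxy)benzoic acid
Conditions: NaOH (3 equiv), EtOH/H2O, reflux; then HCl to pH 2
Reagents that add atoms: sodium hydroxide, [Na+].[OH-]
Why: Plain saponification of an unhindered benzoate; allyl aryl ethers are inert to hydroxide.

Step 7
Reactants: 8 3,4-bis(allyloxy)benzoic acid
Product: 9 3,4-bis(allyloxy)benzoyl chloride
Conditions: (COCl)2 (1.3 equiv), DMF (cat.), CH2Cl2, 0 °C to rt; evaporate, use crude
Reagents that add atoms: oxalyl chloride, ClC(=O)C(=O)Cl
Why: Vilsmeier-catalysed acyl chloride formation gives a non-enolisable, strongly electrophilic acyl donor for the condensation.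

Step 8
Reactants: 5 ethyl 2-[5-(dimethoxymethyl)-2,3-bis(methoxymethoxy)phenyl]acetate; 9 3,4-bis(allyloxy)benzoyl chloride
Product: 11 ethyl 3-[3,4-bis(allyloxy)phenyl]-2-[5-(dimethoxymethyl)-2,3-bis(methoxymethoxy)phenyl]-3-oxopropanoate, via lithium enolate 10 (not isolated)
Conditions: LiN(SiMe3)2 (2.1 equiv), THF, −78 °C, 45 min; then 9 (1.05 equiv), −78 to −20 °C; sat. NH4Cl
Reagents that add atoms: none
Why: Crossed Claisen condensation in which the lithium ester enolate is C-acylated by the aroyl chloride and the second equivalent of base stores the more acidic β-keto ester as its enolate; the new stereocentre is uncontrolled and is erased in step 9.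

Step 9
Reactants: 11 ethyl 3-[3,4-bis(allyloxy)phenyl]-2-[5-(dimethoxymethyl)-2,3-bis(methoxymethoxy)phenyl]-3-oxopropanoate
Product: 14 ethyl 2-[3,4-bis(allyloxy)phenyl]-5-formyl-7-hydroxy-1-benzofuran-3-carboxylate, via catechol keto ester 12 (not isolated), via cyclic hemiketal 13 (not isolated)
Conditions: conc. HCl (5 equiv), EtOH, 60 °C, 3 h; then H2O
Reagents that add atoms: water, O
Why: Acid removes both MOM ethers and the acetal, the phenol ortho to the side chain adds to the aryl ketone and the hemiketal dehydrates to the aromatic furan (cyclodehydration), while allyl ethers and the ethyl ester (EtOH as solvent) are unaffected.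

Step 10
Reactants: 14 ethyl 2-[3,4-bis(allyloxy)phenyl]-5-formyl-7-hydroxy-1-benzofuran-3-carboxylate
Product: 15 ethyl 7-(allyloxy)-2-[3,4-bis(allyloxy)phenyl]-5-formyl-1-benzofuran-3-carboxylate
Conditions: allyl bromide (1.5 equiv), K2CO3 (2 equiv), DMF, rt
Reagents that add atoms: allyl bromide, C=CCBr
Why: Williamson etherification of the single free phenol brings the core into the uniform allyl protection scheme.

Step 11
Reactants: 15 ethyl 7-(allyloxy)-2-[3,4-bis(allyloxy)phenyl]-5-formyl-1-benzofuran-3-carboxylate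
Product: 16 7-(allyloxy)-2-[3,4-bis(allyloxy)phenyl]-5-formyl-1-benzofuran-3-carboxylic acid
Conditions: LiOH·H2O (5 equiv), THF/EtOH/H2O, 60 °C; then 1 M HCl
Reagents that add atoms: lithium hydroxide, [Li+].[OH-]
Why: Saponification of the hindered heteroaryl ester; the non-enolisable aldehyde and the allyl ethers survive dilute hydroxide.

Step 12
Reactants: 17 4-bromocatechol
Product: 18 4-bromo-1,2-bis(allyloxy)benzene
Conditions: allyl bromide (2.5 equiv), K2CO3 (3 equiv), acetone, reflux
Reagents that add atoms: allyl bromide, C=CCBr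
Why: Williamson ether synthesis on both phenols.

Step 13
Reactants: 18 4-bromo-1,2-bis(allyloxy)benzene; 19 methyl (R)-glycidate (methyl (2R)-oxirane-2-carboxylate)
Product: 21 methyl (2R)-3-[3,4-bis(allyloxy)phenyl]-2-hydroxypropanoate, via arylmagnesium bromide 20 (not isolated)
Conditions: Mg, THF, 40 °C; then added slowly to 19 (0.75 equiv), CuI (10 mol%), THF, −40 to −20 °C; sat. NH4Cl
Reagents that add atoms: none
Why: Copper-catalysed SN2 opening of the epoxide at its unsubstituted C3 by the aryl Grignard reagent outruns ester addition at low temperature; C2 is not touched, so the (R) centre of the glycidate becomes the (R) carbinol.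

Step 14
Reactants: 21 methyl (2R)-3-[3,4-bis(allyloxy)phenyl]-2-hydroxypropanoate
Product: 22 (2R)-3-[3,4-bis(allyloxy)phenyl]-2-hydroxypropanoic acid
Conditions: LiOH·H2O (1.5 equiv), THF/H2O, 0 °C to rt; then 1 M HCl
Reagents that add atoms: lithium hydroxide, [Li+].[OH-]
Why: Mild saponification; the α-hydroxy carboxylate does not epimerise.

Step 15
Reactants: 22 (2R)-3-[3,4-bis(allyloxy)phenyl]-2-hydroxypropanoic acid
Product: 23 allyl (2R)-3-[3,4-bis(allyloxy)phenyl]-2-hydroxypropanoate
Conditions: allyl bromide (1.2 equiv), KHCO3 (1.5 equiv), DMF, rt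
Reagents that add atoms: allyl bromide, C=CCBr
Why: SN2 O-alkylation of the carboxylate is selective over the secondary alcohol with the weak base and does not involve the stereocentre.

Step 16
Reactants: 23 allyl (2R)-3-[3,4-bis(allyloxy)phenyl]-2-hydroxypropanoate
Product: 24 3-{[(2R)-1-(allyloxy)-3-[3,4-bis(allyloxy)phenyl]-1-oxopropan-2-yl]oxy}-3-oxopropanoic acid
Conditions: Meldrum's acid (1.1 equiv), toluene, 100 °C, 4 h
Reagents that add atoms: Meldrum's acid (2,2-dimethyl-1,3-dioxane-4,6-dione), CC1(C)OC(=O)CC(=O)O1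
Why: Neutral alcoholysis of Meldrum's acid (acyl transfer with loss of acetone) gives the malonic half ester without risk to the stereocentre.

Step 17
Reactants: 16 7-(allyloxy)-2-[3,4-bis(allyloxy)phenyl]-5-formyl-1-benzofuran-3-carboxylic acid; 23 allyl (2R)-3-[3,4-bis(allyloxy)phenyl]-2-hydroxypropanoate
Product: 26 (2R)-1-(allyloxy)-3-[3,4-bis(allyloxy)phenyl]-1-oxopropan-2-yl 7-(allyloxy)-2-[3,4-bis(allyloxy)phenyl]-5-formyl-1-benzofuran-3-carboxylate, via acid chloride 25 (not isolated)
Conditions: (COCl)2 (1.5 equiv), DMF (cat.), CH2Cl2, 0 °C to rt, evaporate; then 23 (1.2 equiv), pyridine (3 equiv), DMAP (10 mol%), CH2Cl2, 0 °C to rt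
Reagents that add atoms: none
Why: Esterification through the acid chloride with DMAP catalysis (nucleophilic acyl substitution) overcomes the hindrance of the 2-aryl-3-carboxylic acid; the alcohol C–O bond is not broken, so (R) is retained.

Step 18
Reactants: 26 (2R)-1-(allyloxy)-3-[3,4-bis(allyloxy)phenyl]-1-oxopropan-2-yl 7-(allyloxy)-2-[3,4-bis(allyloxy)phenyl]-5-formyl-1-benzofuran-3-carboxylate; 24 3-{[(2R)-1-(allyloxy)-3-[3,4-bis(allyloxy)phenyl]-1-oxopropan-2-yl]oxy}-3-oxopropanoic acid
Product: 28 nona-O-allyl schizotenuin A, (2R)-1-(allyloxy)-3-[3,4-bis(allyloxy)phenyl]-1-oxopropan-2-yl 7-(allyloxy)-5-[(E)-3-{[(2R)-1-(allyloxy)-3-[3,4-bis(allyloxy)phenyl]-1-oxopropan-2-yl]oxy}-3-oxoprop-1-enyl]-2-[3,4-bis(allyloxy)phenyl]-1-benzofuran-3-carboxylate, via arylidene malonic half ester 27 (not isolated)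
Conditions: 24 (1.5 equiv), pyridine, piperidine (0.2 equiv), rt to 50 °C, Ar
Reagents that add atoms: none
Why: Knoevenagel–Doebner condensation (aldol-type addition of the malonic half ester, dehydration, then decarboxylation in pyridine) gives the conjugated ester as the thermodynamically favoured E isomer under conditions too weakly basic to epimerise the α-acyloxy esters.

Step 19
Reactants: 28 nona-O-allyl schizotenuin A
Product: 29 schizotenuin A
Conditions: Pd(PPh3)4 (15 mol%), morpholine (20 equiv), THF, rt, Ar; then 1 M HCl to pH 2, reversed-phase chromatography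
Reagents that add atoms: none
Why: Tsuji–Trost-type allyl transfer from all seven aryl ethers and both esters to morpholine through π-allyl palladium intermediates leaves the two internal esters, the E alkene and both stereocentres untouched.

## Compound list

1 | 5-bromovanillin (3-bromo-4-hydroxy-5-methoxybenzaldehyde) | O=Cc1cc(Br)c(O)c(OC)c1 | starting material
2 | 3-bromo-4,5-dihydroxybenzaldehyde | O=Cc1cc(Br)c(O)c(O)c1 | intermediate
3 | 3-bromo-4,5-bis(methoxymethoxy)benzaldehyde | O=Cc1cc(Br)c(OCOC)c(OCOC)c1 | intermediate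
4 | 1-bromo-5-(dimethoxymethyl)-2,3-bis(methoxymethoxy)benzene | COC(OC)c1cc(Br)c(OCOC)c(OCOC)c1 | intermediate
5 | ethyl 2-[5-(dimethoxymethyl)-2,3-bis(methoxymethoxy)phenyl]acetate | CCOC(=O)Cc1cc(C(OC)OC)cc(OCOC)c1OCOC | intermediate
6 | ethyl 3,4-dihydroxybenzoate | CCOC(=O)c1ccc(O)c(O)c1 | starting material
7 | ethyl 3,4-bis(allyloxy)benzoate | CCOC(=O)c1ccc(OCC=C)c(OCC=C)c1 | intermediate
8 | 3,4-bis(allyloxy)benzoic acid | OC(=O)c1ccc(OCC=C)c(OCC=C)c1 | intermediate
9 | 3,4-bis(allyloxy)benzoyl chloride | ClC(=O)c1ccc(OCC=C)c(OCC=C)c1 | intermediate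
10 | lithium enolate of 5 | CCOC(O[Li])=Cc1cc(C(OC)OC)cc(OCOC)c1OCOC | intermediate (not isolated)
11 | ethyl 3-[3,4-bis(allyloxy)phenyl]-2-[5-(dimethoxymethyl)-2,3-bis(methoxymethoxy)phenyl]-3-oxopropanoate (racemic at C2, keto/enol mixture) | CCOC(=O)C(C(=O)c1ccc(OCC=C)c(OCC=C)c1)c1cc(C(OC)OC)cc(OCOC)c1OCOC | intermediate
12 | ethyl 3-[3,4-bis(allyloxy)phenyl]-2-(5-formyl-2,3-dihydroxyphenyl)-3-oxopropanoate | CCOC(=O)C(C(=O)c1ccc(OCC=C)c(OCC=C)c1)c1cc(C=O)cc(O)c1O | intermediate (not isolated)
13 | ethyl 2-[3,4-bis(allyloxy)phenyl]-5-formyl-2,7-dihydroxy-2,3-dihydro-1-benzofuran-3-carboxylate (mixture of stereoisomers) | CCOC(=O)C1c2cc(C=O)cc(O)c2OC1(O)c1ccc(OCC=C)c(OCC=C)c1 | intermediate (not isolated)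
14 | ethyl 2-[3,4-bis(allyloxy)phenyl]-5-formyl-7-hydroxy-1-benzofuran-3-carboxylate | CCOC(=O)c1c(-c2ccc(OCC=C)c(OCC=C)c2)oc2c(O)cc(C=O)cc12 | intermediate
15 | ethyl 7-(allyloxy)-2-[3,4-bis(allyloxy)phenyl]-5-formyl-1-benzofuran-3-carboxylate | CCOC(=O)c1c(-c2ccc(OCC=C)c(OCC=C)c2)oc2c(OCC=C)cc(C=O)cc12 | intermediate
16 | 7-(allyloxy)-2-[3,4-bis(allyloxy)phenyl]-5-formyl-1-benzofuran-3-carboxylic acid | OC(=O)c1c(-c2ccc(OCC=C)c(OCC=C)c2)oc2c(OCC=C)cc(C=O)cc12 | intermediate
17 | 4-bromocatechol | Oc1ccc(Br)cc1O | starting material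
18 | 4-bromo-1,2-bis(allyloxy)benzene | C=CCOc1ccc(Br)cc1OCC=C | intermediate
19 | methyl (R)-glycidate (methyl (2R)-oxirane-2-carboxylate) | COC(=O)[C@H]1CO1 | starting material
20 | [3,4-bis(allyloxy)phenyl]magnesium bromide | C=CCOc1ccc([Mg]Br)cc1OCC=C | intermediate (not isolated)
21 | methyl (2R)-3-[3,4-bis(allyloxy)phenyl]-2-hydroxypropanoate | COC(=O)[C@H](O)Cc1ccc(OCC=C)c(OCC=C)c1 | intermediate
22 | (2R)-3-[3,4-bis(allyloxy)phenyl]-2-hydroxypropanoic acid | OC(=O)[C@H](O)Cc1ccc(OCC=C)c(OCC=C)c1 | intermediate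
23 | allyl (2R)-3-[3,4-bis(allyloxy)phenyl]-2-hydroxypropanoate | C=CCOC(=O)[C@H](O)Cc1ccc(OCC=C)c(OCC=C)c1 | intermediate
24 | 3-{[(2R)-1-(allyloxy)-3-[3,4-bis(allyloxy)phenyl]-1-oxopropan-2-yl]oxy}-3-oxopropanoic acid | OC(=O)CC(=O)O[C@H](Cc1ccc(OCC=C)c(OCC=C)c1)C(=O)OCC=C | intermediate
25 | 7-(allyloxy)-2-[3,4-bis(allyloxy)phenyl]-5-formyl-1-benzofuran-3-carbonyl chloride | ClC(=O)c1c(-c2ccc(OCC=C)c(OCC=C)c2)oc2c(OCC=C)cc(C=O)cc12 | intermediate (not isolated)
26 | (2R)-1-(allyloxy)-3-[3,4-bis(allyloxy)phenyl]-1-oxopropan-2-yl 7-(allyloxy)-2-[3,4-bis(allyloxy)phenyl]-5-formyl-1-benzofuran-3-carboxylate | O=Cc1cc(OCC=C)c2oc(-c3ccc(OCC=C)c(OCC=C)c3)c(C(=O)O[C@H](Cc3ccc(OCC=C)c(OCC=C)c3)C(=O)OCC=C)c2c1 | intermediate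
27 | arylidene malonic half ester from 26 and 24 (alkene geometry undefined, both ester centres R) | OC(=O)C(=Cc1cc(OCC=C)c2oc(-c3ccc(OCC=C)c(OCC=C)c3)c(C(=O)O[C@H](Cc3ccc(OCC=C)c(OCC=C)c3)C(=O)OCC=C)c2c1)C(=O)O[C@H](Cc1ccc(OCC=C)c(OCC=C)c1)C(=O)OCC=C | intermediate (not isolated)
28 | nona-O-allyl schizotenuin A (E alkene, both centres R) | O=C(/C=C/c1cc(OCC=C)c2oc(-c3ccc(OCC=C)c(OCC=C)c3)c(C(=O)O[C@H](Cc3ccc(OCC=C)c(OCC=C)c3)C(=O)OCC=C)c2c1)O[C@H](Cc1ccc(OCC=C)c(OCC=C)c1)C(=O)OCC=C | intermediate
29 | schizotenuin A | O=C(/C=C/c1cc(O)c2oc(-c3ccc(O)c(O)c3)c(C(=O)O[C@H](Cc3ccc(O)c(O)c3)C(=O)O)c2c1)O[C@H](Cc1ccc(O)c(O)c1)C(=O)O | target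

## Step count and risks

Total step count: 19. Longest linear sequence: 11 steps (steps 1–4, 8–11, 17–19).

The three steps most likely to fail:

The zinc-enolate coupling of step 4 may stall on the ortho-alkoxy, electron-rich bromide, or the zinc bromide formed may attack the acetal and MOM groups. The fallback sets out from 4 and uses a base-mediated malonate arylation instead. Compound 4 is coupled with diethyl malonate (Pd(OAc)2, P(tBu)3·HBF4, K3PO4, toluene, 70 °C) to give diethyl 2-[5-(dimethoxymethyl)-2,3-bis(methoxymethoxy)phenyl]malonate F1. Krapcho dealkoxycarbonylation (LiCl, DMSO, 2 equiv H2O, 130 °C) removes one ester group and the sequence comes back to the route at 5.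

The Knoevenagel–Doebner condensation of step 18 may be slow with the bulky half ester 24, and heating in pyridine/piperidine could erode the two α-acyloxy ester centres or cause aminolysis. The fallback sets out from 23 and forms the same C=C bond by a neutral Wittig olefination. Alcohol 23 is acylated with bromoacetyl bromide (pyridine, CH2Cl2, 0 °C) to give (2R)-1-(allyloxy)-3-[3,4-bis(allyloxy)phenyl]-1-oxopropan-2-yl bromoacetate F2. Triphenylphosphine in toluene converts it into the corresponding triphenylphosphonium bromide F3. Et3N in CH2Cl2 gives the stabilised ylide F4, which reacts with aldehyde 26 at rt to give the E ester, coming back to the route at 28.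

The nine-fold deallylation of step 19 may stop at partly allylated products, C-allylate the freed catechols, or give a polyphenol that is hard to purify from amine and palladium residues. The fallback sets out from 26 and 24, removes the protecting groups before the last C–C bond is made, and so replaces steps 18 and 19. Aldehyde 26 is deallylated (Pd(PPh3)4, morpholine, THF, then acid) to (2R)-3-(3,4-dihydroxyphenyl)-2-{[2-(3,4-dihydroxyphenyl)-5-formyl-7-hydroxy-1-benzofuran-3-carbonyl]oxy}propanoic acid F5. Half ester 24 is deallylated in the same way to (2R)-2-[(carboxyacetyl)oxy]-3-(3,4-dihydroxyphenyl)propanoic acid F6. A protecting-group-free Knoevenagel–Doebner condensation of F5 with F6 (pyridine, piperidine cat., Ar, rt to 50 °C) passes through the unprotected arylidene malonic half ester F7 (not isolated), which loses carbon dioxide, and the sequence comes back to the route at 29.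

## Further compounds

F1 | step 4 | diethyl 2-[5-(dimethoxymethyl)-2,3-bis(methoxymethoxy)phenyl]malonate | CCOC(=O)C(C(=O)OCC)c1cc(C(OC)OC)cc(OCOC)c1OCOC
F2 | step 18 | (2R)-1-(allyloxy)-3-[3,4-bis(allyloxy)phenyl]-1-oxopropan-2-yl bromoacetate | BrCC(=O)O[C@H](Cc1ccc(OCC=C)c(OCC=C)c1)C(=O)OCC=C
F3 | step 18 | {2-[((2R)-1-(allyloxy)-3-[3,4-bis(allyloxy)phenyl]-1-oxopropan-2-yl)oxy]-2-oxoethyl}triphenylphosphonium bromide | [Br-].O=C(C[P+](c1ccccc1)(c1ccccc1)c1ccccc1)O[C@H](Cc1ccc(OCC=C)c(OCC=C)c1)C(=O)OCC=C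
F4 | step 18 | (2R)-1-(allyloxy)-3-[3,4-bis(allyloxy)phenyl]-1-oxopropan-2-yl (triphenylphosphoranylidene)acetate | O=C(C=P(c1ccccc1)(c1ccccc1)c1ccccc1)O[C@H](Cc1ccc(OCC=C)c(OCC=C)c1)C(=O)OCC=C
F5 | step 19 | (2R)-3-(3,4-dihydroxyphenyl)-2-{[2-(3,4-dihydroxyphenyl)-5-formyl-7-hydroxy-1-benzofuran-3-carbonyl]oxy}propanoic acid | O=Cc1cc(O)c2oc(-c3ccc(O)c(O)c3)c(C(=O)O[C@H](Cc3ccc(O)c(O)c3)C(=O)O)c2c1
F6 | step 19 | (2R)-2-[(carboxyacetyl)oxy]-3-(3,4-dihydroxyphenyl)propanoic acid | OC(=O)CC(=O)O[C@H](Cc1ccc(O)c(O)c1)C(=O)O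
F7 | step 19 | unprotected arylidene malonic half ester from F5 and F6 (alkene geometry undefined, both ester centres R) | OC(=O)C(=Cc1cc(O)c2oc(-c3ccc(O)c(O)c3)c(C(=O)O[C@H](Cc3ccc(O)c(O)c3)C(=O)O)c2c1)C(=O)O[C@H](Cc1ccc(O)c(O)c1)C(=O)O
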